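Rings: A = methylcyclohexene, B = cyclohexenone (vinylogous ester), C = cyclopentane, D = dimethyltetrahydrofuran; C-e = enol-ether carbon of rings B/D, C-c = carbinol carbon shared by rings B, C and D; C-2 = ring C carbon that carries the C3 unit.
Cuts (retro): ring D at O–C-e (enol-ether exchange); ring B at C-e–C-c (formal addition of the β-C–H of a vinylogous formate across the ring C ketone); rings A and C together by an intramolecular Diels–Alder reaction of an ocimene-type diene with a cis-enedione; enedione ← tetrasubstituted furan ← tetronate ← β-lithiated β-alkoxyacrylate + chiral aldehyde.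
Forward: two fragments → tetronate → furan (masked cis-enedione) → singlet oxygen → rings A + C in one cycloaddition → epoxy ketone and vinylogous formate → rings B then D in one carbene-catalysed operation → desilylation.
Enabling feature: in the A/C hydrindanone the ring C carbonyl carbon (C-c) and the β-carbon of the β-methoxy enone (C-e) hang cis from adjacent quaternary carbons of ring A in a 1,6 relation, and the tertiary OH on C-2 lies five atoms from C-e, so one umpolung event at C-e closes ring B and sets up ring D.
Stereochemistry: an Evans alkylation sets C-2 (isopropenyl); this centre steers the Diels–Alder face (three centres of rings A/C), is then erased (enone, epoxide) and reset by kinetic protonation; the tether fixes C-c in the key step.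

Key step: step 15

Assumption: centres that are destroyed later (C-5 of 20 and 23, the bridgeheads of 25, the spiro carbon of 29) are carried as mixtures or drawn as the expected isomer; the alkoxy-trans-to-carbonyl isomers of 6 and 31 are taken as the major ones.

Step 1
Reactants: 1 geranyl bromide; 2 methyl acetate
Product: 4 methyl (4E)-5,9-dimethyldeca-4,8-dienoate, via lithium enolate 3 (not isolated)
Conditions: lithium diisopropylamide, THF, −78 °C; then 1, DMPU, −78 → 0 °C
Reagents that add atoms: none
Why: SN2 alkylation of an ester lithium enolate by a primary allylic bromide; the (E)-alkene of the geranyl unit is not touched.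

Step 2
Reactants: 4
Product: 6 methyl (2E,4E)-5,9-dimethyl-2-{[(triisopropylsilyloxy)methoxy]methylidene}deca-4,8-dienoate, via sodium enolate 5 (not isolated)
Conditions: NaH, HCO2Me, THF, 0 °C → rt; then (iPr)3SiOCH2Cl, DMF, 0 °C
Reagents that add atoms: methyl formate COC=O; (triisopropylsiloxy)methyl chloride CC(C)[Si](OCCl)(C(C)C)C(C)C
Why: Crossed Claisen formylation followed by O-alkylation of the enolate with a hard α-chloro ether should give the β-alkoxyacrylate with the alkoxy group trans to the ester, the geometry needed for chelation-assisted lithiation in step 9.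

Step 3
Reactants: 7 (2E)-3-methylpent-2-en-4-yn-1-ol
Product: 8 (2E)-3-methylpenta-2,4-dien-1-ol
Conditions: H2 (1 atm), Pd on CaCO3 poisoned with Pb(OAc)2 (Lindlar catalyst), quinoline, EtOAc, rt
Reagents that add atoms: none
Why: Lindlar semi-hydrogenation stops at the vinyl group and leaves the (E)-trisubstituted alkene in place.

Step 4
Reactants: 8
Product: 9 (3E)-5-bromo-3-methylpenta-1,3-diene
Conditions: PBr3, Et2O, −20 °C
Reagents that add atoms: phosphorus tribromide BrP(Br)Br
Why: Conversion of a primary allylic alcohol into the bromide with PBr3; the conjugated primary bromide is the thermodynamically preferred allylic isomer.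

Step 5
Reactants: 10 (4S)-4-benzyloxazolidin-2-one; 11 3-methylbut-2-enoyl chloride
Product: 13 (4S)-4-benzyl-3-(3-methylbut-2-enoyl)oxazolidin-2-one, via lithium oxazolidinide 12 (not isolated)
Conditions: n-BuLi, THF, −78 °C; then 11, −78 → 0 °C
Reagents that add atoms: none
Why: N-acylation of the lithiated Evans auxiliary by an acid chloride.

Step 6
Reactants: 13; 9
Product: 15 (4S)-4-benzyl-3-[(2S,4E)-5-methyl-2-(prop-1-en-2-yl)hepta-4,6-dienoyl]oxazolidin-2-one, via sodium dienolate 14 (not isolated)
Conditions: NaN(SiMe3)2, THF, −78 °C; then 9, −78 → −40 °C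
Reagents that add atoms: none
Why: Evans alkylation in its deconjugative form: γ-deprotonation gives the chelated (Z)-dienolate, which is alkylated at the α-carbon on the face away from the benzyl group and so sets the (2S) centre that bears the isopropenyl group.

Step 7
Reactants: 15
Product: 16 (2S,4E)-5-methyl-2-(prop-1-en-2-yl)hepta-4,6-dien-1-ol
Conditions: LiBH4, Et2O, H2O (1 equiv), 0 °C
Reagents that add atoms: none
Why: Reductive cleavage of the N-acyl oxazolidinone by LiBH4 gives the primary alcohol and returns the auxiliary without touching the allylic stereocentre.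

Step 8
Reactants: 16
Product: 17 (2S,4E)-5-methyl-2-(prop-1-en-2-yl)hepta-4,6-dienal
Conditions: Dess–Martin periodinane, pyridine, CH2Cl2, 0 °C; used at once
Reagents that add atoms: none
Why: Buffered Dess–Martin oxidation gives the β,γ-unsaturated aldehyde without acid or base that could conjugate the double bond or racemise the α-centre.

Step 9
Reactants: 6; 17
Product: 20 5-[(3S,5E)-2,6-dimethylocta-1,5,7-trien-3-yl]-3-[(2E)-3,7-dimethylocta-2,6-dien-1-yl]-4-[(triisopropylsilyloxy)methoxy]furan-2(5H)-one as both C-5 epimers, via lithiated acrylate 18 (not isolated), via lithium alkoxide 19 (not isolated)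
Conditions: lithium diisopropylamide, THF, −95 °C; then 17, −95 → 0 °C; then H2O
Reagents that add atoms: none
Why: Chelation-assisted β-lithiation of the β-alkoxyacrylate, 1,2-addition of the vinyllithium to the aldehyde and lactonisation of the cis-placed alkoxide onto the ester (tetronate synthesis by way of a β-lithio-β-alkoxyacrylate); the new C-5 centre is erased later.

Step 10
Reactants: 20; 21 5-bromo-2-methylpent-2-ene
Product: 24 2-[(3S,5E)-2,6-dimethylocta-1,5,7-trien-3-yl]-4-[(2E)-3,7-dimethylocta-2,6-dien-1-yl]-5-(4-methylpent-3-en-1-yl)-3-[(triisopropylsilyloxy)methoxy]furan, via Grignard reagent 22 (not isolated), via lactol 23 (not isolated)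
Conditions: 21, Mg, THF, rt; then 20, −40 °C; then camphorsulfonic acid (cat.), 4 Å sieves, CH2Cl2, 0 °C
Reagents that add atoms: none
Why: 1,2-Addition of the Grignard reagent to the lactone carbonyl and acid-catalysed loss of water from the lactol aromatise the butenolide to a furan, which stores the cis-enedione and keeps the allylic stereocentre out of conjugation with a carbonyl group.

Step 11
Reactants: 24
Product: 27 (2S,3aS,7R,7aR)-7-[(2E)-3,7-dimethylocta-2,6-dien-1-yl]-4-methyl-7-(5-methylhex-4-enoyl)-2-(prop-1-en-2-yl)-7a-[(triisopropylsilyloxy)methoxy]-2,3,3a,6,7,7a-hexahydro-1H-inden-1-one, via endoperoxide 25 (not isolated), via enedione 26 (not isolated)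
Conditions: O2, tetraphenylporphyrin (cat.), visible light, CH2Cl2, −78 °C; then Me2S, −78 → 0 °C; then toluene, BHT, 80 °C
Reagents that add atoms: dioxygen O=O
Why: [4+2] addition of singlet oxygen to the electron-rich tetrasubstituted furan and reduction of the endoperoxide unveil the cis-enedione, which then undergoes the intramolecular Diels–Alder reaction through the transition state with the tether carbonyl under the diene (cis ring fusion of rings A and C), the dienophile geometry placing geranyl cis to the alkoxy group and the C-2 centre, which turns its hydrogen toward the diene methyl group, choosing the face.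

Step 12
Reactants: 27
Product: 29 2-spiro-(3,3-dimethyloxirane) ketone derived from 28 (epoxide of the exocyclic C=C; other groups as in 27), via conjugated enone 28 (not isolated)
Conditions: H2O2 (30 % aq.), NaOH, MeOH, 0 °C → rt
Reagents that add atoms: hydrogen peroxide OO
Why: Base moves the β,γ-double bond into conjugation, which erases the relay stereocentre, and Weitz–Scheffer nucleophilic epoxidation then attacks only the enone (as with pulegone), the isolated alkenes being inert to hydroperoxide anion.

Step 13
Reactants: 29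
Product: 31 β-methoxy enone: 29 whose 5-methylhex-4-enoyl group has become (2E)-2-(methoxymethylidene)-5-methylhex-4-enoyl, via sodium enolate 30 (not isolated)
Conditions: NaH, HCO2Et, THF, 0 °C → rt; then Me2SO4, DMF, 0 °C
Reagents that add atoms: ethyl formate CCOC=O; dimethyl sulfate COS(=O)(=O)OC
Why: Claisen formylation can only settle at the CH2 group next to the side-chain ketone (the epoxy ketone has no α-hydrogen) and O-methylation of the resulting enolate gives the vinylogous formate.

Step 14
Reactants: 31
Product: 32 (2R,3aS,7R,7aR)-2-(2-hydroxypropan-2-yl) ketone: 31 with the oxirane opened to H-2 and a tertiary alcohol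
Conditions: SmI2 (2.2 equiv), THF–MeOH, −90 °C
Reagents that add atoms: none
Why: Reductive opening of an α,β-epoxy ketone by SmI2 gives the β-hydroxy ketone, and methanol should protonate the samarium enolate from the convex face (away from ring A and its methyl group), which places the 2-hydroxypropan-2-yl group on the concave face as ring D needs.

Step 15
Reactants: 32
Product: 34 [(triisopropylsilyloxy)methyl] ether of 35 at the ring-fusion hydroxyl next to the quaternary carbon, via ring B carbinol 33 (not isolated)
Conditions: 1,3,4-triphenyl-4,5-dihydro-1H-1,2,4-triazol-5-ylidene (20 mol %), toluene, 60 °C; then DBU (20 mol %), 60 °C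
Reagents that add atoms: none
Why: Proposed new method: the triazolylidene should add to the β-carbon (C-e) of the β-methoxy enone, a 1,2-proton shift then makes C-e the nucleophilic terminus of an O-methyl Breslow-type ene-aminal, this carbon adds to the ring C ketone (C-c) in a 6-exo-trig closure of ring B, and E1cB loss of the carbene restores the enone to give 33. The closest known reaction types are the carbene-catalysed β-umpolung of Michael acceptors (intramolecular β-alkylation of enoates and tail-to-tail dimerisation of acrylates through deoxy-Breslow intermediates), the intramolecular aldehyde–ketone benzoin reaction and the addition of β-lithiated β-alkoxyacrylates to ketones. In the same flask the tertiary alkoxide adds to C-e in a 5-exo-trig mode and methoxide leaves (vinylogous transesterification), which closes ring D. The one new stereocentre, C-c, is set by the tether: the enone hangs from the quaternary carbon on the concave face, so C-e can reach the ketone only from that face and the new hydroxyl ends cis to the neighbouring silyloxymethoxy group. The step needs the ring C ketone to react and not the side-chain ketone, and needs C-2 to keep its configuration; the first is secured because the side-chain carbonyl is the acceptor's own and lies inside the forming ring, the second because the free carbene is used without a stronger base until the ketone is consumed, after which nothing next to C-2 is acidic. Retro-aldol loss of acetone is likewise closed off once C-c has become a carbinol.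

Step 16
Reactants: 34
Product: 35 CNP0323114.1 (target)
Conditions: tetrabutylammonium fluoride, AcOH (1:1), THF, 0 °C → rt
Reagents that add atoms: none
Why: Fluoride cleaves the Si–O bond of the silyloxymethyl ether and the hemiformal anion loses formaldehyde, so that no electrophilic carbon is formed that could bridge the cis-diol.

Compound list
1 | geranyl bromide, (2E)-1-bromo-3,7-dimethylocta-2,6-diene | CC(C)=CCC/C(C)=C/CBr | starting material
2 | methyl acetate | CC(=O)OC | starting material
3 | lithium enolate of methyl acetate | [Li+].C=C([O-])OC | intermediate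
4 | methyl (4E)-5,9-dimethyldeca-4,8-dienoate | CC(C)=CCC/C(C)=C/CCC(=O)OC | intermediate
5 | sodium enolate of methyl (4E)-2-formyl-5,9-dimethyldeca-4,8-dienoate | [Na+].[O-]C=C(C/C=C(\C)CCC=C(C)C)C(=O)OC | intermediate
6 | methyl (2E,4E)-5,9-dimethyl-2-{[(triisopropylsilyloxy)methoxy]methylidene}deca-4,8-dienoate (alkoxy trans to ester) | CC(C)[Si](C(C)C)(C(C)C)OCO/C=C(/C(=O)OC)C/C=C(\C)CCC=C(C)C | intermediate
7 | (2E)-3-methylpent-2-en-4-yn-1-ol | C#C/C(C)=C/CO | starting material
8 | (2E)-3-methylpenta-2,4-dien-1-ol | C=C/C(C)=C/CO | intermediate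
9 | (3E)-5-bromo-3-methylpenta-1,3-diene | C=C/C(C)=C/CBr | intermediate
10 | (4S)-4-benzyloxazolidin-2-one | O=C1N[C@@H](Cc2ccccc2)CO1 | starting material
11 | 3-methylbut-2-enoyl chloride | CC(C)=CC(Cl)=O | starting material
12 | N-lithio salt of 10 | [Li+].O=C1[N-][C@@H](Cc2ccccc2)CO1 | intermediate
13 | (4S)-4-benzyl-3-(3-methylbut-2-enoyl)oxazolidin-2-one | CC(C)=CC(=O)N1[C@@H](Cc2ccccc2)COC1=O | intermediate
14 | sodium (Z)-dienolate of 13 (O and isopropenyl cis) | [Na+].[O-]/C(=C\C(C)=C)N1[C@@H](Cc2ccccc2)COC1=O | intermediate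
15 | (4S)-4-benzyl-3-[(2S,4E)-5-methyl-2-(prop-1-en-2-yl)hepta-4,6-dienoyl]oxazolidin-2-one | C=C/C(C)=C/C[C@@H](C(C)=C)C(=O)N1[C@@H](Cc2ccccc2)COC1=O | intermediate
16 | (2S,4E)-5-methyl-2-(prop-1-en-2-yl)hepta-4,6-dien-1-ol | C=C/C(C)=C/C[C@@H](C(C)=C)CO | intermediate
17 | (2S,4E)-5-methyl-2-(prop-1-en-2-yl)hepta-4,6-dienal | C=C/C(C)=C/C[C@@H](C(C)=C)C=O | intermediate
18 | 6 lithiated at the alkoxy-bearing vinyl carbon (Li cis to the ester) | CC(C)[Si](C(C)C)(C(C)C)OCO/C([Li])=C(/C(=O)OC)C/C=C(\C)CCC=C(C)C | intermediate
19 | lithium alkoxide from addition of 18 to 17 (carbinol carbon cis to the ester; carbinol epimers) | [Li+].C=C/C(C)=C/C[C@@H](C(C)=C)C([O-])/C(OCO[Si](C(C)C)(C(C)C)C(C)C)=C(/C/C=C(\C)CCC=C(C)C)C(=O)OC | intermediate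
20 | 5-[(3S,5E)-2,6-dimethylocta-1,5,7-trien-3-yl]-3-[(2E)-3,7-dimethylocta-2,6-dien-1-yl]-4-[(triisopropylsilyloxy)methoxy]furan-2(5H)-one (C-5 epimers) | C=C/C(C)=C/C[C@@H](C(C)=C)C1OC(=O)C(C/C=C(\C)CCC=C(C)C)=C1OCO[Si](C(C)C)(C(C)C)C(C)C | intermediate
21 | 5-bromo-2-methylpent-2-ene | CC(C)=CCCBr | starting material
22 | (4-methylpent-3-en-1-yl)magnesium bromide | CC(C)=CCC[Mg]Br | intermediate
23 | lactol from 1,2-addition of 22 to 20: the 2-hydroxy-2-(4-methylpent-3-en-1-yl)-2,5-dihydrofuran | C=C/C(C)=C/C[C@@H](C(C)=C)C1OC(O)(CCC=C(C)C)C(C/C=C(\C)CCC=C(C)C)=C1OCO[Si](C(C)C)(C(C)C)C(C)C | intermediate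
24 | 2-[(3S,5E)-2,6-dimethylocta-1,5,7-trien-3-yl]-4-[(2E)-3,7-dimethylocta-2,6-dien-1-yl]-5-(4-methylpent-3-en-1-yl)-3-[(triisopropylsilyloxy)methoxy]furan | C=C/C(C)=C/C[C@@H](C(C)=C)c1oc(CCC=C(C)C)c(C/C=C(\C)CCC=C(C)C)c1OCO[Si](C(C)C)(C(C)C)C(C)C | intermediate
25 | 2,5-endoperoxide of furan 24 (2,3,7-trioxabicyclo[2.2.1]hept-5-ene) | C=C/C(C)=C/C[C@@H](C(C)=C)C12OOC(CCC=C(C)C)(O1)C(C/C=C(\C)CCC=C(C)C)=C2OCO[Si](C(C)C)(C(C)C)C(C)C | intermediate
26 | cis-enedione: 2-geranyl-3-[(triisopropylsilyloxy)methoxy]ene-1,4-dione with the two acyl groups cis; one acyl is 5-methylhex-4-enoyl, the other (2S,4E)-5-methyl-2-(prop-1-en-2-yl)hepta-4,6-dienoyl | C=C/C(C)=C/C[C@@H](C(C)=C)C(=O)/C(OCO[Si](C(C)C)(C(C)C)C(C)C)=C(/C/C=C(\C)CCC=C(C)C)C(=O)CCC=C(C)C | intermediate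
27 | (2S,3aS,7R,7aR)-7-[(2E)-3,7-dimethylocta-2,6-dien-1-yl]-4-methyl-7-(5-methylhex-4-enoyl)-2-(prop-1-en-2-yl)-7a-[(triisopropylsilyloxy)methoxy]-2,3,3a,6,7,7a-hexahydro-1H-inden-1-one | CC(C)=CCC/C(C)=C/C[C@@]1(C(=O)CCC=C(C)C)CC=C(C)[C@@H]2C[C@@H](C(C)=C)C(=O)[C@]12OCO[Si](C(C)C)(C(C)C)C(C)C | intermediate
28 | (3aS,7R,7aR)-2-(propan-2-ylidene) analogue of 27 (conjugated enone) | CC(C)=CCC/C(C)=C/C[C@@]1(C(=O)CCC=C(C)C)CC=C(C)[C@@H]2CC(=C(C)C)C(=O)[C@]12OCO[Si](C(C)C)(C(C)C)C(C)C | intermediate
29 | spiro-epoxy ketone: 28 epoxidised at the exocyclic C=C (oxirane oxygen drawn on the convex face) | CC(C)=CCC/C(C)=C/C[C@@]1(C(=O)CCC=C(C)C)CC=C(C)[C@@H]2C[C@@]3(OC3(C)C)C(=O)[C@]12OCO[Si](C(C)C)(C(C)C)C(C)C | intermediate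
30 | sodium enolate of the 2-formyl derivative of 29 (formyl on the CH2 next to the side-chain ketone) | [Na+].CC(C)=CCC/C(C)=C/C[C@@]1(C(=O)C(CC=C(C)C)=C[O-])CC=C(C)[C@@H]2C[C@@]3(OC3(C)C)C(=O)[C@]12OCO[Si](C(C)C)(C(C)C)C(C)C | intermediate
31 | 29 carrying the (2E)-2-(methoxymethylidene)-5-methylhex-4-enoyl group in place of 5-methylhex-4-enoyl | CC(C)=CCC/C(C)=C/C[C@@]1(C(=O)/C(CC=C(C)C)=C/OC)CC=C(C)[C@@H]2C[C@@]3(OC3(C)C)C(=O)[C@]12OCO[Si](C(C)C)(C(C)C)C(C)C | intermediate
32 | (2R,3aS,7R,7aR)-7-[(2E)-3,7-dimethylocta-2,6-dien-1-yl]-2-(2-hydroxypropan-2-yl)-7-[(2E)-2-(methoxymethylidene)-5-methylhex-4-enoyl]-4-methyl-7a-[(triisopropylsilyloxy)methoxy]-2,3,3a,6,7,7a-hexahydro-1H-inden-1-one | CC(C)=CCC/C(C)=C/C[C@@]1(C(=O)/C(CC=C(C)C)=C/OC)CC=C(C)[C@@H]2C[C@H](C(C)(C)O)C(=O)[C@]12OCO[Si](C(C)C)(C(C)C)C(C)C | intermediate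
33 | ring B carbinol: 34 with ring D still open (free 2-hydroxypropan-2-yl group; OMe on C-e) | CC(C)=CCC/C(C)=C/C[C@]12CC=C(C)[C@@H]3C[C@H](C(C)(C)O)[C@](O)(C(OC)=C(CC=C(C)C)C1=O)[C@@]32OCO[Si](C(C)C)(C(C)C)C(C)C | intermediate
34 | [(triisopropylsilyloxy)methyl] ether of 35 at the hydroxyl on the carbon shared by rings A, B and C | CC(C)=CCC/C(C)=C/C[C@]12CC=C(C)[C@@H]3C[C@@H]4C(C)(C)OC(=C(CC=C(C)C)C1=O)[C@]4(O)[C@@]32OCO[Si](C(C)C)(C(C)C)C(C)C | intermediate
35 | CNP0323114.1: quaternary geranyl carbon R, A/C ring-fusion CH S, C/D ring-fusion CH S, C-c R, carbinol shared by rings A, B and C R | CC(C)=CCC/C(C)=C/C[C@]12CC=C(C)[C@@H]3C[C@@H]4C(C)(C)OC(=C(CC=C(C)C)C1=O)[C@]4(O)[C@@]32O | target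

Total steps: 16. Longest linear sequence: 13 (steps 3, 4, 6–16).

Steps most likely to fail

Step 15 (Proposed new method). The carbene may stop at reversible exchange of methoxide at C-e (addition–elimination) without the proton shift, or epimerisation at C-2 and retro-aldol loss of acetone may outrun ring closure. The fallback uses known chemistry and sets out from 32. Et3SiOSO2CF3 and 2,6-lutidine (CH2Cl2, −78 °C) give the triethylsilyl ether of 32 F1. Lithium 2,2,6,6-tetramethylpiperidide (THF, −95 °C) lithiates C-e with chelation by the enone oxygen (β-lithiation of β-alkoxy enones and β-alkoxyacrylates); the vinyllithium adds at once to the ring C ketone, whose only α-hydrogen is tertiary and shielded, and gives the triethylsilyl ether of 33 F2. Tetrabutylammonium fluoride (THF, 0 °C → rt) then removes both silyl groups, the tertiary alkoxide closes ring D with loss of methoxide, and the route is rejoined at 35.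

Step 11. Ene oxidation of the trisubstituted alkenes or [4+2] oxygenation of the diene may compete with the furan, and the β,γ-unsaturated ketone may move into conjugation (loss of the relay centre) before the cycloaddition. The fallback sets out from 20. Grignard reagent 22 is added at −78 °C and the mixture is worked up at pH 7 without acid, so that the open-chain γ-hydroxy enone F3 (in equilibrium with lactol 23) is kept. Dess–Martin periodinane with pyridine (CH2Cl2, 0 °C) oxidises its secondary alcohol to enedione 26, which is heated as in step 11; the route is rejoined at 27 without light, oxygen or a furan.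

Step 10. The Grignard reagent may deprotonate the acidic C-5 hydrogen of the tetronate or add to C-4 with loss of the alkoxy group in place of 1,2-addition. The fallback sets out from 20. KN(SiMe3)2 and then N-phenylbis(trifluoromethanesulfonimide) (THF, −78 °C) enolise toward C-5 and trap the 2-oxidofuran as the 2-furyl triflate F4. Bromide 21 is converted with zinc dust (THF, LiCl) into (4-methylpent-3-en-1-yl)zinc bromide F5, and Negishi coupling of F4 with F5 under Pd(PPh3)4 (THF, 40 °C) puts in the side chain and returns to the route at 24.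

Further compounds
F1 | step 15 | triethylsilyl ether of 32 at the tertiary alcohol | CC(C)=CCC/C(C)=C/C[C@@]1(C(=O)/C(CC=C(C)C)=C/OC)CC=C(C)[C@@H]2C[C@H](C(C)(C)O[Si](CC)(CC)CC)C(=O)[C@]12OCO[Si](C(C)C)(C(C)C)C(C)C
F2 | step 15 | triethylsilyl ether of 33 at the side-chain tertiary alcohol (ring B closed) | CC(C)=CCC/C(C)=C/C[C@]12CC=C(C)[C@@H]3C[C@H](C(C)(C)O[Si](CC)(CC)CC)[C@](O)(C(OC)=C(CC=C(C)C)C1=O)[C@@]32OCO[Si](C(C)C)(C(C)C)C(C)C
F3 | step 11 | open-chain γ-hydroxy enone (ring-opened form of lactol 23; carbinol carbon cis to the ketone) | C=C/C(C)=C/C[C@@H](C(C)=C)C(O)/C(OCO[Si](C(C)C)(C(C)C)C(C)C)=C(/C/C=C(\C)CCC=C(C)C)C(=O)CCC=C(C)C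
F4 | step 10 | 2-furyl triflate: 24 with trifluoromethanesulfonyloxy in place of the 4-methylpent-3-en-1-yl group | C=C/C(C)=C/C[C@@H](C(C)=C)c1oc(OS(=O)(=O)C(F)(F)F)c(C/C=C(\C)CCC=C(C)C)c1OCO[Si](C(C)C)(C(C)C)C(C)C
F5 | step 10 | (4-methylpent-3-en-1-yl)zinc bromide | CC(C)=CCC[Zn]Br
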